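The hexasubstituted phloroglucinol ring, oxygenated at C1, C3 and C5 with a different carbon substituent on each carbon between them, is cut into a 3-alkoxycyclobutenone (four ring carbons, two oxygens) and a prenyl siloxyalkyne (two ring carbons, the third oxygen). One thermal Danheiser benzannulation forms the C(OH)–C(prenyl) and C(OSi)–C(H) bonds and closes the benzene ring with five substituents placed regiospecifically; the lone ring C–H is acylated afterwards. The precursor is a racemic 3-benzyloxycyclobutenone carrying the O-benzylated pyranonylmethyl group at C4, built by ketene–ynol ether [2+2]; benzyl and silyl ethers allow an acid-free C-acylation and deprotection at −78 °C.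

Key step: step 11

Remark (protecting groups): the ring oxygen delivered by the cyclobutenone and the pyranone 4-oxygen are carried as benzyl ethers, because after C-acylation a methyl or ethyl ether beside the ketone would be the second ortho oxygen and would not respond to chelation-controlled boron trichloride, whereas benzyl ethers ionise at −78 °C without chelation.
Remark (structures): the regiochemical mapping of the annulation (hydroxyl from the ketene carbonyl, prenyl ortho to it, silyloxy meta, free ring CH between the silyloxy and alkoxy carbons) was checked against the target and needs no correction.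
Assumption: (S)-2-methylbutanoic acid of high enantiomeric purity, allylmalonic acid and ethynylmagnesium bromide (THF solution) are taken as commercial.

Step 1
Reactants: 1 pentan-3-one
Product: 2 (Z)-3-(trimethylsilyloxy)pent-2-ene
Conditions: TMSOTf, Et3N, CH2Cl2, 0 °C
Reagents that add atoms: trimethylsilyl trifluoromethanesulfonate, C[Si](C)(C)OS(=O)(=O)C(F)(F)F
Why: Soft enolisation and O-silylation of a symmetrical ketone (silyl enol ether formation) should be clean, and the double-bond geometry is irrelevant because this carbon pair becomes C5–C6 of the aromatic pyranone.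

Step 2
Reactants: 3 allylmalonic acid
Product: 4 allylmalonyl dichloride
Conditions: SOCl2, DMF (cat.), 45 °C; distillation under reduced pressure
Reagents that add atoms: thionyl chloride, O=S(Cl)Cl
Why: Acid chloride formation from a malonic acid with thionyl chloride is routine, and the mild temperature keeps decarboxylation in check.

Step 3
Reactants: 2 (Z)-3-(trimethylsilyloxy)pent-2-ene; 4 allylmalonyl dichloride
Product: 5 3-allyl-6-ethyl-4-hydroxy-5-methyl-2H-pyran-2-one
Conditions: Et2O, −78 °C → rt
Reagents that add atoms: none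
Why: Cyclocondensation of a silyl enol ether with a malonyl dichloride (C-acylation of the enol silane, then O-acylative lactonisation) is an established route to 4-hydroxy-2-pyranones and places allyl at C3, methyl at C5 and ethyl at C6 unambiguously.

Step 4
Reactants: 5 3-allyl-6-ethyl-4-hydroxy-5-methyl-2H-pyran-2-one
Product: 6 3-allyl-4-(benzyloxy)-6-ethyl-5-methyl-2H-pyran-2-one
Conditions: BnBr, K2CO3, DMF, rt
Reagents that add atoms: benzyl bromide, BrCc1ccccc1
Why: Williamson O-alkylation of the acidic vinylogous acid should occur mainly at O4 because C3 is blocked, and any isomeric 2-benzyloxy-4-pyranone is to be removed by chromatography.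

Step 5
Reactants: 6 3-allyl-4-(benzyloxy)-6-ethyl-5-methyl-2H-pyran-2-one
Product: 7 4-(benzyloxy)-6-ethyl-3-(3-hydroxypropyl)-5-methyl-2H-pyran-2-one
Conditions: 9-BBN, THF, 0 °C → rt; then 30% H2O2, pH 7 phosphate buffer, 0 °C → rt
Reagents that add atoms: hydrogen peroxide, OO
Why: Anti-Markovnikov hydroboration–oxidation with bulky 9-BBN should select the terminal alkene over the tetrasubstituted pyranone olefins, and the buffered oxidation avoids alkoxide attack on the vinylogous ester.

Step 6
Reactants: 7 4-(benzyloxy)-6-ethyl-3-(3-hydroxypropyl)-5-methyl-2H-pyran-2-one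
Product: 8 3-[4-(benzyloxy)-6-ethyl-5-methyl-2-oxo-2H-pyran-3-yl]propanoic acid
Conditions: TEMPO (cat.), PhI(OAc)2, MeCN/H2O (1:1), rt
Reagents that add atoms: water, O
Why: Oxoammonium (TEMPO)-catalysed oxidation of a primary alcohol through the aldehyde hydrate to the carboxylic acid is mild enough for the benzyl enol ether and the lactone.

Step 7
Reactants: 9 benzyl alcohol; 10 trichloroethylene
Product: 13 benzyloxyacetylene, via benzyl (E)-1,2-dichlorovinyl ether 11 (not isolated), via lithium (benzyloxy)ethynide 12 (not isolated)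
Conditions: KH, THF, 0 °C; Cl2C=CHCl, −50 °C → rt; n-BuLi (2.4 equiv), −78 → −40 °C; MeOH, −78 °C
Reagents that add atoms: none
Why: One-pot ynol ether synthesis (alkoxide addition–elimination on trichloroethylene, then dehydrochlorination and chlorine–lithium exchange with butyllithium and cold protonation) is established for alkoxyacetylenes, and keeping the product below 25 °C avoids sigmatropic rearrangement of the benzyl alkynyl ether.

Step 8
Reactants: 8 3-[4-(benzyloxy)-6-ethyl-5-methyl-2-oxo-2H-pyran-3-yl]propanoic acid; 13 benzyloxyacetylene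
Product: 16 4-(benzyloxy)-3-{[2-(benzyloxy)-4-oxocyclobut-2-en-1-yl]methyl}-6-ethyl-5-methyl-2H-pyran-2-one (racemic), via acid chloride 14 (not isolated), via ketene 15 (not isolated)
Conditions: (COCl)2, DMF (cat.), CH2Cl2, 0 °C → rt, evaporate below 25 °C; then slow addition to 13 (2 equiv), Et3N, CH2Cl2, 0 °C → rt
Reagents that add atoms: none
Why: Dehydrochlorination of the acid chloride gives an aldoketene that is trapped as it forms by the electron-rich ynol ether in a regioselective ketene–alkyne [2+2] cycloaddition (ketene carbonyl carbon to the unsubstituted alkyne carbon), giving the 3-alkoxycyclobutenone whose C4 stereocentre is formed racemic and is erased in step 11.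

Step 9
Reactants: 17 prenyl bromide (1-bromo-3-methylbut-2-ene); 18 ethynylmagnesium bromide
Product: 19 5-methylhex-4-en-1-yne
Conditions: CuCl (5 mol%), THF, 0 → 40 °C
Reagents that add atoms: none
Why: Copper-catalysed coupling of an alkynyl Grignard reagent with a primary allylic bromide should give the skipped enyne by attack at the unhindered α-carbon, and the volatile product is purified by distillation.

Step 10
Reactants: 19 5-methylhex-4-en-1-yne
Product: 22 triisopropyl[(5-methylhex-4-en-1-yn-1-yl)oxy]silane, via lithium acetylide 20 (not isolated), via lithium ynolate 21 (not isolated)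
Conditions: LiHMDS, THF, −78 °C; t-BuOOLi (from t-BuOOH/LiHMDS), −78 → 0 °C; TIPSOTf, −78 → 0 °C
Reagents that add atoms: tert-butyl hydroperoxide, CC(C)(C)OO; triisopropylsilyl trifluoromethanesulfonate, CC(C)[Si](OS(=O)(=O)C(F)(F)F)(C(C)C)C(C)C
Why: Oxygenation of a lithium acetylide by lithium tert-butyl peroxide gives the lithium ynolate, which the bulky silyl triflate traps on oxygen (acetylide-to-ynolate oxidation and O-silylation), while LiHMDS is too weak a base to touch the doubly activated CH2 of the skipped enyne.

Step 11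
Reactants: 16 4-(benzyloxy)-3-{[2-(benzyloxy)-4-oxocyclobut-2-en-1-yl]methyl}-6-ethyl-5-methyl-2H-pyran-2-one; 22 triisopropyl[(5-methylhex-4-en-1-yn-1-yl)oxy]silane
Product: 27 4-(benzyloxy)-3-{[6-(benzyloxy)-2-hydroxy-3-(3-methylbut-2-en-1-yl)-4-(triisopropylsilyloxy)phenyl]methyl}-6-ethyl-5-methyl-2H-pyran-2-one, via vinylketene 23 (not isolated), via vinylcyclobutenone 24 (not isolated), via dienylketene 25 (not isolated), via cyclohexadienone 26 (not isolated)
Conditions: 22 (1.3 equiv), degassed toluene, 80 °C then 110 °C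
Reagents that add atoms: none
Why: Thermal 4π-electrocyclic opening of cyclobutenone 16 (C4 substituent rotating outward) gives vinylketene 23, which undergoes a regioselective [2+2] cycloaddition with the electron-rich siloxyalkyne to give 2-vinylcyclobutenone 24; a second, reversible 4π opening then delivers dienylketene 25, whose 6π electrocyclisation gives cyclohexadienone 26 and, after tautomerisation, phenol 27. The closest known reaction type is the Danheiser benzannulation of cyclobutenones with siloxy- and alkoxyalkynes, here applied to a 4-substituted 3-alkoxycyclobutenone. The benzene ring is closed by a thermally allowed disrotatory 6π electrocyclisation of the dienylketene (bond between the ketene carbon and the CH(CH2-pyranonyl) terminus), after the two new σ-bonds, C(OH)–C(prenyl) and C(OSi)–C(H), have been set in the [2+2] step. No stereocentre is created, and the racemic C4 centre of 16 disappears on aromatisation. The step needs one selectivity, the orientation of the ketene–alkyne [2+2], and this is secured by the polarisation of the ynol ether, whose prenyl-bearing carbon is the nucleophile that attacks the ketene carbonyl carbon, so that prenyl ends up ortho and silyloxy meta to the new hydroxyl. The neutral, purely thermal conditions should spare the prenyl olefin, the benzyl ethers and the pyranone, and the doubly flanked phenol formed is a poor trap for residual vinylketene.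

Step 12
Reactants: 27 4-(benzyloxy)-3-{[6-(benzyloxy)-2-hydroxy-3-(3-methylbut-2-en-1-yl)-4-(triisopropylsilyloxy)phenyl]methyl}-6-ethyl-5-methyl-2H-pyran-2-one
Product: 28 4-(benzyloxy)-3-{[6-(benzyloxy)-2,4-dihydroxy-3-(3-methylbut-2-en-1-yl)phenyl]methyl}-6-ethyl-5-methyl-2H-pyran-2-one
Conditions: TBAF, AcOH, THF, 0 °C → rt
Reagents that add atoms: none
Why: Fluoride-mediated cleavage of the aryl silyl ether, buffered with acetic acid so that the electron-rich phenoxide is never free, should leave both benzyl ethers, the prenyl group and the pyranone untouched.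

Step 13
Reactants: 29 (S)-2-methylbutanoic acid
Product: 30 (S)-2-methylbutanoyl chloride
Conditions: (COCl)2, DMF (cat.), CH2Cl2, 0 °C → rt; solvent exchange to toluene
Reagents that add atoms: oxalyl chloride, O=C(Cl)C(=O)Cl
Why: Acid chloride formation under base-free conditions at or below room temperature should not enolise the α-stereocentre, so the (S) configuration of the commercial acid is carried over.

Step 14
Reactants: 28 4-(benzyloxy)-3-{[6-(benzyloxy)-2,4-dihydroxy-3-(3-methylbut-2-en-1-yl)phenyl]methyl}-6-ethyl-5-methyl-2H-pyran-2-one; 30 (S)-2-methylbutanoyl chloride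
Product: 32 4-(benzyloxy)-3-{[2-(benzyloxy)-4,6-dihydroxy-3-[(2S)-2-methylbutanoyl]-5-(3-methylbut-2-en-1-yl)phenyl]methyl}-6-ethyl-5-methyl-2H-pyran-2-one, via bis(bromomagnesium) phenolate 31 (not isolated)
Conditions: EtMgBr (2.0 equiv), Et2O/toluene, −20 → 0 °C; then 30 (1.1 equiv), toluene, 0 °C → rt; aq NH4Cl
Reagents that add atoms: none
Why: Deprotonation of both phenols gives aryloxymagnesium bromide 31, in which magnesium binds the acid chloride and delivers the acyl group to the only free ring carbon, ortho to O–Mg (metal-template ortho C-acylation of a magnesium phenolate, a Friedel–Crafts acylation run without Brønsted or strong Lewis acid), so the prenyl group flanked by two phenolic oxygens is not exposed to acid and the α-stereocentre of 30, never treated with an amine base, should be retained.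

Step 15
Reactants: 32 4-(benzyloxy)-3-{[2-(benzyloxy)-4,6-dihydroxy-3-[(2S)-2-methylbutanoyl]-5-(3-methylbut-2-en-1-yl)phenyl]methyl}-6-ethyl-5-methyl-2H-pyran-2-one
Product: 33 6-ethyl-4-hydroxy-5-methyl-3-{[2,4,6-trihydroxy-3-[(2S)-2-methylbutanoyl]-5-(3-methylbut-2-en-1-yl)phenyl]methyl}-2H-pyran-2-one
Conditions: BCl3 (1 M in CH2Cl2), C6HMe5, CH2Cl2, −78 °C; MeOH/CHCl3 quench at −78 °C
Reagents that add atoms: none
Why: Boron trichloride with pentamethylbenzene as a non-basic cation scavenger cleaves benzyl ethers at −78 °C without needing chelation (Lewis-acid debenzylation), so the aryl benzyl ether beside the ketone and the vinylogous benzyl ester should both fall quickly, under conditions cold and short enough to spare the prenyl group and the enolisable (S)-stereocentre.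

Compound list
1 | pentan-3-one | CCC(=O)CC | starting material
2 | (Z)-3-(trimethylsilyloxy)pent-2-ene | C/C=C(/CC)O[Si](C)(C)C | intermediate
3 | allylmalonic acid | C=CCC(C(=O)O)C(=O)O | starting material
4 | allylmalonyl dichloride | C=CCC(C(=O)Cl)C(=O)Cl | intermediate
5 | 3-allyl-6-ethyl-4-hydroxy-5-methyl-2H-pyran-2-one | CCc1oc(=O)c(CC=C)c(O)c1C | intermediate
6 | 3-allyl-4-(benzyloxy)-6-ethyl-5-methyl-2H-pyran-2-one | CCc1oc(=O)c(CC=C)c(OCc2ccccc2)c1C | intermediate
7 | 4-(benzyloxy)-6-ethyl-3-(3-hydroxypropyl)-5-methyl-2H-pyran-2-one | CCc1oc(=O)c(CCCO)c(OCc2ccccc2)c1C | intermediate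
8 | 3-[4-(benzyloxy)-6-ethyl-5-methyl-2-oxo-2H-pyran-3-yl]propanoic acid | CCc1oc(=O)c(CCC(=O)O)c(OCc2ccccc2)c1C | intermediate
9 | benzyl alcohol | OCc1ccccc1 | starting material
10 | trichloroethylene | ClC=C(Cl)Cl | starting material
11 | benzyl (E)-1,2-dichlorovinyl ether | Cl/C=C(/Cl)OCc1ccccc1 | intermediate (not isolated)
12 | lithium (benzyloxy)ethynide | [Li]C#COCc1ccccc1 | intermediate (not isolated)
13 | benzyloxyacetylene [(ethynyloxy)methylbenzene] | C#COCc1ccccc1 | intermediate
14 | 3-[4-(benzyloxy)-6-ethyl-5-methyl-2-oxo-2H-pyran-3-yl]propanoyl chloride | CCc1oc(=O)c(CCC(=O)Cl)c(OCc2ccccc2)c1C | intermediate (not isolated)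
15 | 3-[4-(benzyloxy)-6-ethyl-5-methyl-2-oxo-2H-pyran-3-yl]prop-1-en-1-one (ketene) | CCc1oc(=O)c(CC=C=O)c(OCc2ccccc2)c1C | intermediate (not isolated)
16 | 4-(benzyloxy)-3-{[2-(benzyloxy)-4-oxocyclobut-2-en-1-yl]methyl}-6-ethyl-5-methyl-2H-pyran-2-one (racemic) | CCc1oc(=O)c(CC2C(=O)C=C2OCc3ccccc3)c(OCc4ccccc4)c1C | intermediate
17 | prenyl bromide (1-bromo-3-methylbut-2-ene) | CC(C)=CCBr | starting material
18 | ethynylmagnesium bromide | C#C[Mg]Br | starting material
19 | 5-methylhex-4-en-1-yne | C#CCC=C(C)C | intermediate
20 | lithium 5-methylhex-4-en-1-yn-1-ide | [Li]C#CCC=C(C)C | intermediate (not isolated)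
21 | lithium 5-methylhex-4-en-1-yn-1-olate (ynolate) | [Li]OC#CCC=C(C)C | intermediate (not isolated)
22 | triisopropyl[(5-methylhex-4-en-1-yn-1-yl)oxy]silane | CC(C)=CCC#CO[Si](C(C)C)(C(C)C)C(C)C | intermediate
23 | (3Z)-3-(benzyloxy)-5-[4-(benzyloxy)-6-ethyl-5-methyl-2-oxo-2H-pyran-3-yl]penta-1,3-dien-1-one (vinylketene) | O=C=C/C(OCc1ccccc1)=C/Cc1c(OCc2ccccc2)c(C)c(CC)oc1=O | intermediate (not isolated)
24 | 4-{(1Z)-1-(benzyloxy)-3-[4-(benzyloxy)-6-ethyl-5-methyl-2-oxo-2H-pyran-3-yl]prop-1-en-1-yl}-2-(3-methylbut-2-en-1-yl)-3-(triisopropylsilyloxy)cyclobut-2-en-1-one (racemic) | O=C1C(CC=C(C)C)=C(O[Si](C(C)C)(C(C)C)C(C)C)C1/C(OCc1ccccc1)=C/Cc1c(OCc2ccccc2)c(C)c(CC)oc1=O | intermediate (not isolated)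
25 | (3E,5Z)-5-(benzyloxy)-7-[4-(benzyloxy)-6-ethyl-5-methyl-2-oxo-2H-pyran-3-yl]-2-(3-methylbut-2-en-1-yl)-3-(triisopropylsilyloxy)hepta-1,3,5-trien-1-one (dienylketene) | O=C=C(CC=C(C)C)/C(O[Si](C(C)C)(C(C)C)C(C)C)=C\C(OCc1ccccc1)=C\Cc1c(OCc2ccccc2)c(C)c(CC)oc1=O | intermediate (not isolated)
26 | 5-(benzyloxy)-6-{[4-(benzyloxy)-6-ethyl-5-methyl-2-oxo-2H-pyran-3-yl]methyl}-2-(3-methylbut-2-en-1-yl)-3-(triisopropylsilyloxy)cyclohexa-2,4-dien-1-one (racemic) | O=C1C(CC=C(C)C)=C(O[Si](C(C)C)(C(C)C)C(C)C)C=C(OCc2ccccc2)C1Cc1c(OCc2ccccc2)c(C)c(CC)oc1=O | intermediate (not isolated)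
27 | 4-(benzyloxy)-3-{[6-(benzyloxy)-2-hydroxy-3-(3-methylbut-2-en-1-yl)-4-(triisopropylsilyloxy)phenyl]methyl}-6-ethyl-5-methyl-2H-pyran-2-one | CCc1oc(=O)c(Cc2c(O)c(CC=C(C)C)c(O[Si](C(C)C)(C(C)C)C(C)C)cc2OCc3ccccc3)c(OCc4ccccc4)c1C | intermediate
28 | 4-(benzyloxy)-3-{[6-(benzyloxy)-2,4-dihydroxy-3-(3-methylbut-2-en-1-yl)phenyl]methyl}-6-ethyl-5-methyl-2H-pyran-2-one | CCc1oc(=O)c(Cc2c(O)c(CC=C(C)C)c(O)cc2OCc3ccccc3)c(OCc4ccccc4)c1C | intermediate
29 | (S)-2-methylbutanoic acid | CC[C@H](C)C(=O)O | starting material
30 | (S)-2-methylbutanoyl chloride | CC[C@H](C)C(=O)Cl | intermediate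
31 | bis(bromomagnesium) 2,4-diphenolate of 28 | CCc1oc(=O)c(Cc2c(O[Mg]Br)c(CC=C(C)C)c(O[Mg]Br)cc2OCc3ccccc3)c(OCc4ccccc4)c1C | intermediate (not isolated)
32 | 4-(benzyloxy)-3-{[2-(benzyloxy)-4,6-dihydroxy-3-[(2S)-2-methylbutanoyl]-5-(3-methylbut-2-en-1-yl)phenyl]methyl}-6-ethyl-5-methyl-2H-pyran-2-one | CCc1oc(=O)c(Cc2c(O)c(CC=C(C)C)c(O)c(C(=O)[C@@H](C)CC)c2OCc3ccccc3)c(OCc4ccccc4)c1C | intermediate
33 | 6-ethyl-4-hydroxy-5-methyl-3-{[2,4,6-trihydroxy-3-[(2S)-2-methylbutanoyl]-5-(3-methylbut-2-en-1-yl)phenyl]methyl}-2H-pyran-2-one | CCc1oc(=O)c(Cc2c(O)c(CC=C(C)C)c(O)c(C(=O)[C@@H](C)CC)c2O)c(O)c1C | target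

Total step count: 15.
Longest linear sequence: 10 steps (steps 1, 3, 4, 5, 6, 8, 11, 12, 14, 15).

Steps most likely to fail

Step 11. The donor-substituted cyclobutenone may open slowly, so the siloxyalkyne could decay thermally (silyl migration to a silylketene) first. Vinylketene 23 could also be lost by dimerisation or by capture by the phenol being formed, or the cascade could stall at 24. The fallback sets out from 16 and 22 and triggers the first ring opening with light instead of heat. Irradiation of the two partners at room temperature (medium-pressure mercury lamp, Pyrex filter, degassed toluene) should give vinylcyclobutenone 24, which is then isolated. A separate short thermolysis in toluene at 110 °C carries 24 through the second 4π opening and 6π closure, and the route is rejoined at 27. This staged photochemical variant makes no compound outside the compound list (F0).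

Step 8. The aldoketene may dimerise faster than it is trapped, because the ynol ether cannot be used in large excess, and chloride may strip the benzyl group from acid chloride 14 with lactonisation. The fallback generates the same ketene by Wolff rearrangement, at low stationary concentration and without an acid chloride. It sets out from 6:
- Lemieux–Johnson cleavage of the allyl group (OsO4 cat., NaIO4, 2,6-lutidine, dioxane/H2O) gives [4-(benzyloxy)-6-ethyl-5-methyl-2-oxo-2H-pyran-3-yl]acetaldehyde F1.
- Pinnick oxidation (NaClO2, NaH2PO4, 2-methylbut-2-ene) gives [4-(benzyloxy)-6-ethyl-5-methyl-2-oxo-2H-pyran-3-yl]acetic acid F2.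
- Activation with isobutyl chloroformate and N-methylmorpholine at −15 °C gives the isobutyl carbonic mixed anhydride F3.
- Diazomethane converts this into 4-(benzyloxy)-3-(3-diazo-2-oxopropyl)-6-ethyl-5-methyl-2H-pyran-2-one F4.
- Silver benzoate/Et3N in THF at room temperature in the presence of 13 then effects the Wolff rearrangement to ketene 15, which is trapped by [2+2] cycloaddition, rejoining the route at 16.

Step 14. O-acylation of the magnesium phenolate may outrun C-acylation at the crowded ring carbon. The fallback sets out from silyl ether 27 and activates the electrophile instead of the nucleophile. A Friedel–Crafts acylation with 30 and SnCl4 in CH2Cl2 at −78 → −40 °C, with 2,6-di-tert-butyl-4-methylpyridine as proton trap, gives 4-(benzyloxy)-3-{[2-(benzyloxy)-6-hydroxy-3-[(2S)-2-methylbutanoyl]-5-(3-methylbut-2-en-1-yl)-4-(triisopropylsilyloxy)phenyl]methyl}-6-ethyl-5-methyl-2H-pyran-2-one F5. Buffered desilylation (TBAF, AcOH, THF) then rejoins the route at 32.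

Further compounds
F0 | step 11 | none | none
F1 | step 8 | [4-(benzyloxy)-6-ethyl-5-methyl-2-oxo-2H-pyran-3-yl]acetaldehyde | CCc1oc(=O)c(CC=O)c(OCc2ccccc2)c1C
F2 | step 8 | [4-(benzyloxy)-6-ethyl-5-methyl-2-oxo-2H-pyran-3-yl]acetic acid | CCc1oc(=O)c(CC(=O)O)c(OCc2ccccc2)c1C
F3 | step 8 | [4-(benzyloxy)-6-ethyl-5-methyl-2-oxo-2H-pyran-3-yl]acetic isobutyl carbonic anhydride | CCc1oc(=O)c(CC(=O)OC(=O)OCC(C)C)c(OCc2ccccc2)c1C
F4 | step 8 | 4-(benzyloxy)-3-(3-diazo-2-oxopropyl)-6-ethyl-5-methyl-2H-pyran-2-one | CCc1oc(=O)c(CC(=O)C=[N+]=[N-])c(OCc2ccccc2)c1C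
F5 | step 14 | 4-(benzyloxy)-3-{[2-(benzyloxy)-6-hydroxy-3-[(2S)-2-methylbutanoyl]-5-(3-methylbut-2-en-1-yl)-4-(triisopropylsilyloxy)phenyl]methyl}-6-ethyl-5-methyl-2H-pyran-2-one | CCc1oc(=O)c(Cc2c(O)c(CC=C(C)C)c(O[Si](C(C)C)(C(C)C)C(C)C)c(C(=O)[C@@H](C)CC)c2OCc3ccccc3)c(OCc4ccccc4)c1C
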